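**Plan**
- Each 4-methoxy-3-methyl-2-pyrone is attached through C-6 to a quaternary cyclobutane carbon. Its O-1, C-6 and C-5 are read as an acetyl group on that carbon, and C-2, C-3 (with its methyl) and C-4 as a methylmalonyl unit, so both rings are cut at C-4–C-5 and at O-1–C-2.
- This leads back to a cis-1,2-diacetyl-1,2-dimethylcyclobutane, used as its bis(silyl enol ether), with the two carboxyl groups held as an acetonide-bridged cis-diol. The cyclobutane is then cut into 2,3-dimethylmaleic anhydride and the acetonide of cis-2-butene-1,4-diol.
- Forward: a [2+2] photocycloaddition makes the four-membered ring, the anhydride becomes two methyl ketones and then two silyl enol ethers, and both pyrone rings are closed in one operation with methylmalonyl dichloride. O-Methylation, acetonide removal and oxidation then give the diacid.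
- Stereochemistry: the cis-dimethyl pair comes from the cyclic anhydride and the cis pair of oxymethyl arms from the cyclic alkene. Their placement on the same face comes from exo closure in the photoaddition. The quaternary centres are never touched again, and the two CH centres are at risk only at the aldehyde stage of step 11.

Key step: step 8

Assumption: the four stereodescriptors of the target describe an achiral meso compound (mirror plane through the midpoints of the two ring bonds that join like carbons), so only relative configuration has to be controlled.

Convention for names: "acetonide core" means a cis-1,2-dimethylcyclobutane (C-1 and C-2 quaternary) whose C-3 and C-4 are bridged by CH2–O–C(CH3)2–O–CH2 (a cis-fused 2,2-dimethyl-1,3-dioxepane) on the face of the two methyl groups. The two functional arms at C-1 and C-2 are cis to each other and lie on the opposite face, together with H-3 and H-4.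

**Step 1**
Reactants: 1 cis-2-butene-1,4-diol
Product: 2 2,2-dimethyl-4,7-dihydro-1,3-dioxepine
Conditions: 2,2-dimethoxypropane, TsOH (cat.), CH2Cl2, rt; distillation
Reagents that add atoms: 2,2-dimethoxypropane, COC(C)(C)OC
Why: Acid-catalysed transketalisation should close the seven-membered isopropylidene acetal from the cis-diol only, driven by removal of methanol, and forms no stereocentre.

**Step 2**
Reactants: 2 2,2-dimethyl-4,7-dihydro-1,3-dioxepine; 3 2,3-dimethylmaleic anhydride
Product: 4 cis-anti-cis photoadduct, the acetonide core with C-1 and C-2 joined by C(=O)–O–C(=O) as a cis-fused five-membered anhydride (meso)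
Conditions: hν (medium-pressure Hg lamp, Pyrex, λ > 300 nm), acetophenone (sensitiser), MeCN, 10 °C, 2 in excess; crystallisation
Reagents that add atoms: none
Why: In this triplet-sensitised [2+2] photocycloaddition of a dialkylmaleic anhydride to a cyclic cis-alkene, the ring of each partner should enforce a cis fusion (cis-dimethyl and cis-oxymethyl pairs), and the 1,4-biradical is expected to close on the exo side so that the anhydride and dioxepane rings end up on opposite faces, as is usual for cyclic partners.

**Step 3**
Reactants: 4 cis-anti-cis anhydride photoadduct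
Product: 5 1,2-bis(hydroxymethyl) acetonide core (diol)
Conditions: LiAlH4, THF, 0 °C to reflux; then H2O, aq. NaOH
Reagents that add atoms: none
Why: LiAlH4 reduction of a cyclic anhydride should proceed through the lactone to the 1,4-diol, the carbons next to the carbonyls being quaternary and therefore unable to epimerise, while the acetonide is inert to hydride.

**Step 4**
Reactants: 5 1,2-bis(hydroxymethyl) acetonide core
Product: 6 1,2-diformyl acetonide core (dialdehyde)
Conditions: (COCl)2, DMSO, CH2Cl2, −78 °C; Et3N, −78 to 0 °C
Reagents that add atoms: none
Why: In the Swern oxidation both neopentyl alcohols are converted into alkoxysulfonium ions before base is added, so the dialdehyde should form without passing through a lactol that would be oxidised on to the lactone, and the product has no α-hydrogen.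

**Step 5**
Reactants: 6 1,2-diformyl acetonide core
Product: 7 1,2-bis(1-hydroxyethyl) acetonide core (mixture of carbinol epimers, used as such)
Conditions: MeMgBr (excess), THF, −78 °C to rt; aq. NH4Cl
Reagents that add atoms: methylmagnesium bromide, C[Mg]Br
Why: Grignard addition to the two non-enolisable aldehydes should go to the diol when excess reagent and warming reopen any magnesium lactolate formed after the first addition, and the configuration of the new carbinol centres is irrelevant because both are oxidised in step 6.

**Step 6**
Reactants: 7 1,2-bis(1-hydroxyethyl) acetonide core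
Product: 8 1,2-diacetyl acetonide core (diketone)
Conditions: (COCl)2, DMSO, CH2Cl2, −78 °C; Et3N, −78 to 0 °C
Reagents that add atoms: none
Why: Swern oxidation of the two secondary alcohols should give the bis(methyl ketone) without acid that could open the acetonide, and only the methyl groups carry α-hydrogens, so the ring stereocentres are safe.

**Step 7**
Reactants: 8 1,2-diacetyl acetonide core
Product: 9 1,2-bis[1-(trimethylsilyloxy)ethenyl] acetonide core
Conditions: LDA and Me3SiCl premixed, THF, −78 °C, slow addition of 8; then Et3N, pentane, cold aq. NaHCO3 wash; used at once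
Reagents that add atoms: chlorotrimethylsilane, C[Si](C)(C)Cl
Why: Kinetic enolisation under internal-quench conditions can only remove a methyl proton, because the other α-carbon is quaternary, and the chlorosilane already present should trap each lithium enolate as a silyl enol ether before it can add to the neighbouring acetyl group in an aldol reaction.

**Step 8**
Reactants: 9 1,2-bis[1-(trimethylsilyloxy)ethenyl] acetonide core; 10 methylmalonyl dichloride (distilled before use)
Product: 12 1,2-bis(4-hydroxy-3-methyl-2-oxo-2H-pyran-6-yl) acetonide core, via bis(3,5-dioxoacyl chloride) 11 (not isolated)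
Conditions: 10 (2.4 equiv), 2,6-di-tert-butyl-4-methylpyridine (2.5 equiv), Et2O, −78 °C to rt, slow addition of 9; extraction into aq. NaHCO3, then citric acid to pH 4
Reagents that add atoms: none
Why: The CH2 terminus of each silyl enol ether attacks one acyl chloride of 10 (or the chlorocarbonyl ketene formed from it) with loss of Me3SiCl to give 11, whose enolised ring-side carbonyl oxygen then displaces the second chloride and the product tautomerises to the 4-hydroxy-2-pyrone, so that each arm gains its C-4–C-5 and O-1–C-2 bonds. The closest known reaction is the synthesis of 6-substituted 4-hydroxy-2-pyrones from ketone silyl enol ethers and malonyl dichlorides, here run twice on one substrate. Each of the two rings closes by a 6-exo-trig O-acylation (lactonisation). No stereocentre is formed, the CH(CH3) centres of 11 vanish on enolisation, and the four ring stereocentres are remote and not acidic under these conditions. The step needs carbon-before-oxygen acylation and closure within one arm: the first is secured by the soft, unhindered methylene terminus one atom away from the quaternary carbon, the second by six-membered lactonisation outrunning a nine-membered diketone bridge between the two cis arms, helped by adding 9 slowly to excess 10. The hindered pyridine only takes up hydrogen chloride, which protects the acetonide and the unreacted enol ether, and the absence of strong base excludes aldol closure of the 1,4-dicarbonyl array to a cyclopentenone.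

**Step 9**
Reactants: 12 1,2-bis(4-hydroxy-3-methyl-2-oxo-2H-pyran-6-yl) acetonide core
Product: 13 1,2-bis(4-methoxy-3-methyl-2-oxo-2H-pyran-6-yl) acetonide core
Conditions: Me2SO4, K2CO3, acetone, reflux
Reagents that add atoms: dimethyl sulfate, COS(=O)(=O)OC
Why: O-Alkylation of the acidic 4-hydroxy-2-pyrone (a vinylogous carboxylic acid) with dimethyl sulfate and K2CO3 should take place at the C-4 oxygen, the usual outcome for this hard electrophile, giving the 4-methoxy-2-pyrone rather than the 2-methoxy-4-pyrone, and the acetonide is stable to the base.

**Step 10**
Reactants: 13 1,2-bis(4-methoxy-3-methyl-2-oxo-2H-pyran-6-yl) acetonide core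
Product: 14 3,4-bis(hydroxymethyl)-1,2-dimethyl-1,2-bis(4-methoxy-3-methyl-2-oxo-2H-pyran-6-yl)cyclobutane (pyrones cis to each other and trans to the two cis hydroxymethyl groups)
Conditions: AcOH–H2O 4:1, 40 °C
Reagents that add atoms: none
Why: Acid-catalysed acetal hydrolysis of the seven-membered isopropylidene ketal should be fast in dilute aqueous acid, which leaves the methoxypyrone (a vinylogous ester) intact.

**Step 11**
Reactants: 14 diol
Product: 15 3,4-diformyl-1,2-dimethyl-1,2-bis(4-methoxy-3-methyl-2-oxo-2H-pyran-6-yl)cyclobutane (same relative configuration, crude)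
Conditions: (COCl)2, DMSO, CH2Cl2, −78 °C; iPr2NEt, −78 to −40 °C; cold pH 7 buffer
Reagents that add atoms: none
Why: Swern oxidation again activates both hydroxyls before base is added and so avoids the lactol and lactone, while the hindered amine, low temperature and neutral quench should keep the two α-CH aldehyde centres in the cis configuration set in step 2.

**Step 12**
Reactants: 15 dialdehyde
Product: 16 (1R,2S,3R,4S)-3,4-bis(4-methoxy-3-methyl-2-oxo-2H-pyran-6-yl)-3,4-dimethylcyclobutane-1,2-dicarboxylic acid (meso, the target)
Conditions: NaClO2, NaH2PO4, 2-methyl-2-butene, t-BuOH–H2O, 0 °C to rt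
Reagents that add atoms: sodium chlorite, [Na+].[O-]Cl=O
Why: Pinnick oxidation with chlorous acid should convert both aldehydes (or their cyclic hydrate) into carboxylic acids in a weakly acidic buffer that does not enolise the α-centres, while 2-methyl-2-butene removes hypochlorous acid before it can chlorinate the pyrone rings.

**Compound list**
1 | cis-2-butene-1,4-diol | OC/C=C\CO | starting material
2 | 2,2-dimethyl-4,7-dihydro-1,3-dioxepine | CC1(C)OCC=CCO1 | intermediate
3 | 2,3-dimethylmaleic anhydride | CC1=C(C)C(=O)OC1=O | starting material
4 | cis-anti-cis photoadduct: acetonide core with cis-fused 1,2-dicarboxylic anhydride (meso) | O=C1OC(=O)[C@@]2(C)[C@H]3[C@H](COC(C)(C)OC3)[C@]21C | intermediate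
5 | 1,2-bis(hydroxymethyl) acetonide core | OC[C@@]1(C)[C@H]2[C@H](COC(C)(C)OC2)[C@@]1(C)CO | intermediate
6 | 1,2-diformyl acetonide core | O=C[C@@]1(C)[C@H]2[C@H](COC(C)(C)OC2)[C@@]1(C)C=O | intermediate
7 | 1,2-bis(1-hydroxyethyl) acetonide core (carbinol epimers) | CC(O)[C@@]1(C)[C@H]2[C@H](COC(C)(C)OC2)[C@@]1(C)C(C)O | intermediate
8 | 1,2-diacetyl acetonide core | CC(=O)[C@@]1(C)[C@H]2[C@H](COC(C)(C)OC2)[C@@]1(C)C(C)=O | intermediate
9 | 1,2-bis[1-(trimethylsilyloxy)ethenyl] acetonide core | C=C(O[Si](C)(C)C)[C@@]1(C)[C@H]2[C@H](COC(C)(C)OC2)[C@@]1(C)C(=C)O[Si](C)(C)C | intermediate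
10 | methylmalonyl dichloride | CC(C(=O)Cl)C(=O)Cl | starting material
11 | 1,2-bis(5-chloro-4-methyl-3,5-dioxopentanoyl) acetonide core (not isolated) | CC(C(=O)Cl)C(=O)CC(=O)[C@@]1(C)[C@H]2[C@H](COC(C)(C)OC2)[C@@]1(C)C(=O)CC(=O)C(C)C(=O)Cl | intermediate
12 | 1,2-bis(4-hydroxy-3-methyl-2-oxo-2H-pyran-6-yl) acetonide core | Oc1cc([C@@]2(C)[C@H]3[C@H](COC(C)(C)OC3)[C@@]2(C)c2cc(O)c(C)c(=O)o2)oc(=O)c1C | intermediate
13 | 1,2-bis(4-methoxy-3-methyl-2-oxo-2H-pyran-6-yl) acetonide core | COc1cc([C@@]2(C)[C@H]3[C@H](COC(C)(C)OC3)[C@@]2(C)c2cc(OC)c(C)c(=O)o2)oc(=O)c1C | intermediate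
14 | 3,4-bis(hydroxymethyl)-1,2-dimethyl-1,2-bis(4-methoxy-3-methyl-2-oxo-2H-pyran-6-yl)cyclobutane | COc1cc([C@@]2(C)[C@H](CO)[C@H](CO)[C@@]2(C)c2cc(OC)c(C)c(=O)o2)oc(=O)c1C | intermediate
15 | 3,4-diformyl-1,2-dimethyl-1,2-bis(4-methoxy-3-methyl-2-oxo-2H-pyran-6-yl)cyclobutane | COc1cc([C@@]2(C)[C@H](C=O)[C@H](C=O)[C@@]2(C)c2cc(OC)c(C)c(=O)o2)oc(=O)c1C | intermediate
16 | (1R,2S,3R,4S)-3,4-bis(4-methoxy-3-methyl-2-oxo-2H-pyran-6-yl)-3,4-dimethylcyclobutane-1,2-dicarboxylic acid | COc1cc([C@@]2(C)[C@H](C(=O)O)[C@H](C(=O)O)[C@@]2(C)c2cc(OC)c(C)c(=O)o2)oc(=O)c1C | target

**Count**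
Total step count: 12. Longest linear sequence: 12 steps (1 to 16); 3 and 10 are bought and enter in steps 2 and 8.

**Steps most likely to fail**

1. Step 8 (double pyrone annulation). O-Acylation of the enol ethers, or coupling of two molecules through one malonyl unit, may compete with ring closure. Hydrogen chloride that escapes the buffer may also strip the acetonide and the silyl groups before the second arm has reacted. The fallback sets out from dialdehyde 6 and comes back at 12. The dianion of methyl 2-methyl-3-oxobutanoate (NaH, then n-BuLi, THF, −78 °C, in excess) is added through its terminal carbon to both formyl groups to give the bis(δ-hydroxy-β-keto ester) F1. Oxidation with Dess–Martin periodinane gives the bis(3,5-dioxo ester) F2. Heating with DBU in toluene lactonises each arm with loss of methanol to give 12. This builds each ring from the aldehyde carbon and a four-carbon keto ester instead of from an enol ether and a malonyl unit, and all three operations are standard in pyrone synthesis.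

2. Step 2 (photocycloaddition). The biradical may close with poor facial selectivity, giving the cis-syn-cis adduct beside the wanted one, and the excited carbonyl compounds may abstract hydrogen from the allylic acetal CH2 groups. The fallback sets out from 3 and comes back at 5. Irradiation of 3 with but-2-yne-1,4-diol under the same sensitised conditions gives the cis-fused cyclobutene anhydride diol F3, in which no facial question arises. 2-Methoxypropene with pyridinium p-toluenesulfonate in CH2Cl2 closes the acetonide to give the cyclobutene anhydride acetonide F4. LiAlH4 then gives the cyclobutene diol F5. Hydrogenation with [Ir(cod)(PCy3)(py)]PF6 under H2 in CH2Cl2, directed by the two hydroxymethyl groups, should deliver both hydrogens to the face that carries them and so give 5. The relative configuration is then set by a directed hydrogenation instead of by the photochemical ring closure.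

3. Step 7 (bis-silylation). A mono-enolate may close onto the neighbouring acetyl group by an aldol reaction before it is silylated, which leads to a bicyclic cyclopentenone, and the bis(enol ether) may hydrolyse during isolation. The fallback sets out from dialdehyde 6 and comes back at 9. Addition of Me3SiCH2MgCl to both formyl groups gives the bis(β-hydroxysilane) F6. Swern oxidation gives the bis(α-trimethylsilyl ketone) F7. Heating in toluene at 110–140 °C should move each silyl group from carbon to oxygen (thermal 1,3-silyl shift of a β-ketosilane) to give 9 without any enolate being formed.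

**Further compounds**
F1 | step 8 | 1,2-bis(1-hydroxy-5-methoxy-4-methyl-3,5-dioxopentyl) acetonide core | COC(=O)C(C)C(=O)CC(O)[C@@]1(C)[C@H]2[C@H](COC(C)(C)OC2)[C@@]1(C)C(O)CC(=O)C(C)C(=O)OC
F2 | step 8 | 1,2-bis(5-methoxy-4-methyl-3,5-dioxopentanoyl) acetonide core | COC(=O)C(C)C(=O)CC(=O)[C@@]1(C)[C@H]2[C@H](COC(C)(C)OC2)[C@@]1(C)C(=O)CC(=O)C(C)C(=O)OC
F3 | step 2 | cis-6,7-bis(hydroxymethyl)-1,5-dimethyl-3-oxabicyclo[3.2.0]hept-6-ene-2,4-dione | O=C1OC(=O)[C@@]2(C)C(CO)=C(CO)[C@]21C
F4 | step 2 | acetonide of F3 (2,2-dimethyl-1,3-dioxepine fused at the cyclobutene double bond) | O=C1OC(=O)[C@@]2(C)C3=C(COC(C)(C)OC3)[C@]21C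
F5 | step 2 | cyclobutene analogue of 5: cis-1,2-bis(hydroxymethyl)-1,2-dimethylcyclobut-3-ene with the 3,4-acetonide bridge | OC[C@@]1(C)C2=C(COC(C)(C)OC2)[C@@]1(C)CO
F6 | step 7 | 1,2-bis[1-hydroxy-2-(trimethylsilyl)ethyl] acetonide core | C[Si](C)(C)CC(O)[C@@]1(C)[C@H]2[C@H](COC(C)(C)OC2)[C@@]1(C)C(O)C[Si](C)(C)C
F7 | step 7 | 1,2-bis[(trimethylsilyl)acetyl] acetonide core | C[Si](C)(C)CC(=O)[C@@]1(C)[C@H]2[C@H](COC(C)(C)OC2)[C@@]1(C)C(=O)C[Si](C)(C)C
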